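**Retrosynthetic overview**
1. Target ⇐ acyclic (E,Z,E)-tetraene ketol, in one flask: thermal 6π-electrocyclization (cyclohexadiene ring) and 1O2 [4+2] (dioxabicycle), then PPh3 collapse of the endoperoxide to the vinyl epoxide.
2. Tetraene ⇐ Suzuki–Miyaura union of a pyranyl (Z)-dienyl iodide with an alkenylboronate made in situ from an enyne ketol.
3. Enyne ketol ⇐ Sonogashira coupling of propyne with the syn-aldol of pentan-3-one and 2-bromoacrolein (Paterson aldol sets both side-chain stereocentres).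
4. Dienyl iodide ⇐ vinylogous aldol/elimination of 2-ethyl-6-methoxy-3,5-dimethylpyran-4-one with (Z)-3-iodo-2-methylacrolein; pyranone ⇐ triketide cyclization and O-methylation.
5. Ring order: pyranone (step 2), then cyclohexadiene and endoperoxide together, then oxirane (all in step 11).

Assumption: the facial sense of Ipc2B (Z)-enolates is taken to parallel Brown's Ipc2B crotylation, so the triflate made beforehand from (−)-α-pinene (BH3·SMe2, then TfOH) is specified for the (4R,5R) aldol.

**Route**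

Step 1
Reactants: 1 methyl 2-methyl-3-oxopentanoate; 2 N-methoxy-N-methylpropanamide
Product: 3 methyl 2,4-dimethyl-3,5-dioxoheptanoate
Conditions: NaH, THF, 0 °C; n-BuLi, 0 °C; then 2, 0 °C → rt; aq HCl
Reagents that add atoms: none
Why: Claisen-type γ-acylation of the β-keto ester dianion (Huckin–Weiler) by the Weinreb amide, whose stable tetrahedral adduct prevents over-addition; the stereocentres are epimerizable and vanish in step 2.

Step 2
Reactants: 3 methyl 2,4-dimethyl-3,5-dioxoheptanoate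
Product: 4 6-ethyl-4-hydroxy-3,5-dimethyl-2H-pyran-2-one
Conditions: DBU, PhMe, reflux
Reagents that add atoms: none
Why: base-mediated enol lactonization of the 3,5-diketo ester (addition–elimination at the ester) closes the 4-hydroxy-2-pyranone ring with loss of methanol.

Step 3
Reactants: 4 6-ethyl-4-hydroxy-3,5-dimethyl-2H-pyran-2-one
Product: 5 2-ethyl-6-methoxy-3,5-dimethyl-4H-pyran-4-one
Conditions: MeOTf, CH2Cl2, rt; aq NaHCO3
Reagents that add atoms: methyl triflate, COS(=O)(=O)C(F)(F)F
Why: Beak-type O-methylation: the hard methylating agent alkylates the lactone carbonyl oxygen, and loss of the hydroxyl proton gives the α-methoxy-γ-pyranone rather than the 4-methoxy-2-pyranone.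

Step 4
Reactants: 6 prop-2-yn-1-ol
Product: 7 (2Z)-3-iodo-2-methylprop-2-en-1-ol
Conditions: MeMgBr (2.5 equiv), CuI (10 mol%), THF, 0 °C → rt; then I2, −78 → 0 °C; aq NH4Cl
Reagents that add atoms: methylmagnesium bromide, C[Mg]Br; iodine, II
Why: CuI-catalysed anti-carbomagnesiation of the magnesium propargyl alkoxide (Duboudin reaction) gives a chelated alkenylmagnesium with Mg cis to CH2O, and iodinolysis with retention fixes the Z geometry.

Step 5
Reactants: 7 (2Z)-3-iodo-2-methylprop-2-en-1-ol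
Product: 8 (2Z)-3-iodo-2-methylprop-2-enal
Conditions: MnO2, CH2Cl2, rt, dark
Reagents that add atoms: none
Why: MnO2 allylic oxidation is neutral, stops at the enal and does not isomerize the (Z)-iodoalkene.

Step 6
Reactants: 5 2-ethyl-6-methoxy-3,5-dimethyl-4H-pyran-4-one; 8 (2Z)-3-iodo-2-methylprop-2-enal
Product: 11 2-[(2E,4Z)-5-iodo-4-methylpenta-2,4-dien-2-yl]-6-methoxy-3,5-dimethyl-4H-pyran-4-one, via lithium aldolate 9 (not isolated), via mesylate 10 (not isolated)
Conditions: LiN(SiMe3)2, THF, −78 °C; 8; then MsCl, −78 → 0 °C; then DBU, rt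
Reagents that add atoms: none
Why: vinylogous deprotonation of the pyranone ethyl group, 1,2-aldol addition to the enal, then mesylation and E1cB elimination give the conjugated E-alkene (pyranyl trans to the chain) while the (Z)-iodoalkene is untouched.

Step 7
Reactants: 12 prop-2-enal
Product: 14 2-bromoprop-2-enal, via dibromopropanal 13 (not isolated)
Conditions: Br2, CH2Cl2, −78 °C; then Et3N, −78 → 0 °C
Reagents that add atoms: bromine, BrBr
Why: alkene bromination followed by E1cB dehydrobromination through the acidic α-hydrogen gives the α-bromo enal, which is used fresh.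

Step 8
Reactants: 14 2-bromoprop-2-enal; 15 pentan-3-one
Product: 18 (4R,5R)-6-bromo-5-hydroxy-4-methylhept-6-en-3-one, via enol borinate 16 (not isolated), via boron aldolate 17 (not isolated)
Conditions: Ipc2BOTf [from (−)-α-pinene], i-Pr2NEt, CH2Cl2, −78 °C; then 14, −78 → −20 °C; MeOH, pH 7 buffer, H2O2, 0 °C
Reagents that add atoms: none
Why: Paterson aldol: the (Z)-enol diisopinocampheylborinate reacts through a closed chair (Zimmerman–Traxler) transition state to give the syn diad, and the Ipc ligands select the aldehyde Re face to set 4R and 5R (about 90% ee expected for an α-substituted enal).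

Step 9
Reactants: 18 (4R,5R)-6-bromo-5-hydroxy-4-methylhept-6-en-3-one; 19 propyne
Product: 20 (4R,5R)-5-hydroxy-4-methyl-6-methylidenenon-7-yn-3-one
Conditions: PdCl2(PPh3)2 (3 mol%), CuI (5 mol%), i-Pr2NH, THF, 0 °C → rt
Reagents that add atoms: none
Why: Sonogashira coupling of the 2-bromoallylic alcohol proceeds under mild amine conditions that leave the β-hydroxy ketone and both stereocentres untouched.

Step 10
Reactants: 20 (4R,5R)-5-hydroxy-4-methyl-6-methylidenenon-7-yn-3-one; 11 2-[(2E,4Z)-5-iodo-4-methylpenta-2,4-dien-2-yl]-6-methoxy-3,5-dimethyl-4H-pyran-4-one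
Product: 22 (4R,5R,7E,9Z,11E)-5-hydroxy-12-(6-methoxy-3,5-dimethyl-4-oxo-4H-pyran-2-yl)-4,8,10-trimethyl-6-methylidenetrideca-7,9,11-trien-3-one, via alkenylboronate 21 (not isolated)
Conditions: CuCl (5 mol%), PPh3 (6 mol%), NaOt-Bu (6 mol%), B2pin2, MeOH, THF, rt; then 11, Pd(dppf)Cl2 (5 mol%), aq K3PO4, rt, dark
Reagents that add atoms: none
Why: CuCl/PPh3-catalysed syn-protoboration of the 1,3-enyne puts boron on the methyl-bearing alkyne carbon (copper sits on the carbon conjugated to the alkene), and Suzuki–Miyaura coupling with retention at both partners gives the (E,Z,E)-triene, which is kept at room temperature so that it does not cyclize.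

Step 11
Reactants: 22 (4R,5R,7E,9Z,11E)-5-hydroxy-12-(6-methoxy-3,5-dimethyl-4-oxo-4H-pyran-2-yl)-4,8,10-trimethyl-6-methylidenetrideca-7,9,11-trien-3-one
Product: 25 (4R,5R)-5-hydroxy-6-[(1R,4R,5R,6S)-4-(6-methoxy-3,5-dimethyl-4-oxo-4H-pyran-2-yl)-2,4,6-trimethyl-7-oxabicyclo[4.1.0]hept-2-en-5-yl]-4-methylhept-6-en-3-one, via cyclohexadiene 23 (not isolated), via endoperoxide 24 (not isolated)
Conditions: PhMe, 100 °C, dark, Ar; then CH2Cl2, tetraphenylporphyrin (TPP, 1 mol%), O2, visible light, −20 °C; then PPh3, −20 °C → rt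
Reagents that add atoms: dioxygen (as singlet oxygen), O=O
Why: thermal disrotatory 6π-electrocyclization of the (E,Z,E)-triene places pyranyl and side chain cis, Schenck [4+2] photooxygenation adds 1O2 to the diene face anti to both, and PPh3 attacks the less hindered peroxide oxygen (on the CH bridgehead) so that the other oxygen closes SN2′ to the C–C(Me) epoxide on that same face (phosphine deoxygenation of a 1,4-endoperoxide to a vinyl epoxide); the two disrotatory senses differ only through the remote carbinol, so the ring-epimeric series forms alongside in comparable amount and is removed by chromatography.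

**Compound list**
1 | methyl 2-methyl-3-oxopentanoate | CCC(=O)C(C)C(=O)OC | starting material
2 | N-methoxy-N-methylpropanamide | CCC(=O)N(C)OC | starting material
3 | methyl 2,4-dimethyl-3,5-dioxoheptanoate (stereo/tautomer mixture) | CCC(=O)C(C)C(=O)C(C)C(=O)OC | intermediate
4 | 6-ethyl-4-hydroxy-3,5-dimethyl-2H-pyran-2-one | CCc1oc(=O)c(C)c(O)c1C | intermediate
5 | 2-ethyl-6-methoxy-3,5-dimethyl-4H-pyran-4-one | CCc1oc(OC)c(C)c(=O)c1C | intermediate
6 | prop-2-yn-1-ol | C#CCO | starting material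
7 | (2Z)-3-iodo-2-methylprop-2-en-1-ol | OC/C(C)=C\I | intermediate
8 | (2Z)-3-iodo-2-methylprop-2-enal | O=C/C(C)=C\I | intermediate
9 | lithium (1Z)-1-iodo-4-(6-methoxy-3,5-dimethyl-4-oxo-4H-pyran-2-yl)-2-methylpent-1-en-3-olate (diastereomer mixture, not isolated) | COc1oc(C(C)C(O[Li])/C(C)=C\I)c(C)c(=O)c1C | intermediate
10 | (1Z)-1-iodo-4-(6-methoxy-3,5-dimethyl-4-oxo-4H-pyran-2-yl)-2-methylpent-1-en-3-yl methanesulfonate (not isolated) | COc1oc(C(C)C(OS(C)(=O)=O)/C(C)=C\I)c(C)c(=O)c1C | intermediate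
11 | 2-[(2E,4Z)-5-iodo-4-methylpenta-2,4-dien-2-yl]-6-methoxy-3,5-dimethyl-4H-pyran-4-one | COc1oc(/C(C)=C/C(C)=C\I)c(C)c(=O)c1C | intermediate
12 | prop-2-enal (acrolein) | C=CC=O | starting material
13 | 2,3-dibromopropanal (not isolated) | O=CC(Br)CBr | intermediate
14 | 2-bromoprop-2-enal | C=C(Br)C=O | intermediate
15 | pentan-3-one | CCC(=O)CC | starting material
16 | (Z)-pent-2-en-3-yl bis[(1S,2R,3S,5S)-isopinocampheyl]borinate (not isolated) | C/C=C(/CC)OB([C@H]1C[C@H]2C[C@H](C2(C)C)[C@@H]1C)[C@H]1C[C@H]2C[C@H](C2(C)C)[C@@H]1C | intermediate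
17 | (4R,5R)-6-bromo-4-methyl-3-oxohept-6-en-5-yl diisopinocampheylborinate (not isolated) | C=C(Br)[C@H](OB([C@H]1C[C@H]2C[C@H](C2(C)C)[C@@H]1C)[C@H]1C[C@H]2C[C@H](C2(C)C)[C@@H]1C)[C@@H](C)C(=O)CC | intermediate
18 | (4R,5R)-6-bromo-5-hydroxy-4-methylhept-6-en-3-one | C=C(Br)[C@H](O)[C@@H](C)C(=O)CC | intermediate
19 | propyne | CC#C | starting material
20 | (4R,5R)-5-hydroxy-4-methyl-6-methylidenenon-7-yn-3-one | CC#CC(=C)[C@H](O)[C@@H](C)C(=O)CC | intermediate
21 | (4R,5R,7Z)-5-hydroxy-4-methyl-6-methylidene-8-(4,4,5,5-tetramethyl-1,3,2-dioxaborolan-2-yl)non-7-en-3-one (not isolated) | C=C([C@H](O)[C@@H](C)C(=O)CC)/C=C(\C)B1OC(C)(C)C(C)(C)O1 | intermediate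
22 | (4R,5R,7E,9Z,11E)-5-hydroxy-12-(6-methoxy-3,5-dimethyl-4-oxo-4H-pyran-2-yl)-4,8,10-trimethyl-6-methylidenetrideca-7,9,11-trien-3-one | C=C([C@H](O)[C@@H](C)C(=O)CC)/C=C(C)/C=C(C)\C=C(/C)c1oc(OC)c(C)c(=O)c1C | intermediate
23 | (4R,5R)-5-hydroxy-6-[(1R,6R)-6-(6-methoxy-3,5-dimethyl-4-oxo-4H-pyran-2-yl)-2,4,6-trimethylcyclohexa-2,4-dien-1-yl]-4-methylhept-6-en-3-one (pyranyl and side chain cis, not isolated) | C=C([C@H](O)[C@@H](C)C(=O)CC)[C@H]1C(C)=CC(C)=C[C@@]1(C)c1oc(OC)c(C)c(=O)c1C | intermediate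
24 | endoperoxide of 23: O2 added across the two diene termini as a 2,3-dioxabicyclo[2.2.2]oct-5-ene, peroxide bridge anti to pyranyl and side chain (not isolated) | C=C([C@H](O)[C@@H](C)C(=O)CC)[C@H]1[C@]2(C)OO[C@@H](C(C)=C2)[C@@]1(C)c1oc(OC)c(C)c(=O)c1C | intermediate
25 | (4R,5R)-5-hydroxy-6-[(1R,4R,5R,6S)-4-(6-methoxy-3,5-dimethyl-4-oxo-4H-pyran-2-yl)-2,4,6-trimethyl-7-oxabicyclo[4.1.0]hept-2-en-5-yl]-4-methylhept-6-en-3-one (CNP0233636.2) | C=C([C@H](O)[C@@H](C)C(=O)CC)[C@H]1[C@]2(C)O[C@@H]2C(C)=C[C@@]1(C)c1oc(OC)c(C)c(=O)c1C | target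

**Step count and risks**

Total step count: 11. Longest linear sequence: 6 steps (1 → 2 → 3 → 6 → 10 → 11, counted from compound 1).

The three steps most likely to fail:

Step 8. The facial sense and ee of the Ipc-controlled aldol are the weak point, and the ee of 25 equals the ee of 18. The fallback is auxiliary control, setting out from 14. Compound 14 is added to the Bu2BOTf/i-Pr2NEt enolate of commercial (R)-4-benzyl-3-propanoyl-1,3-oxazolidin-2-one to give the Evans syn imide (R)-4-benzyl-3-[(2R,3R)-4-bromo-3-hydroxy-2-methylpent-4-enoyl]-1,3-oxazolidin-2-one F1. Transamidation (MeONHMe·HCl, Me3Al) gives the Weinreb amide (2R,3R)-4-bromo-3-hydroxy-N-methoxy-N,2-dimethylpent-4-enamide F2, and EtMgBr converts it into 18, where the route is rejoined.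

Step 10. The free ketol may not survive the CuCl/alkoxide and aqueous K3PO4 stages (retro-aldol, ketone borylation), and the protoboration regiochemistry is untested on this enyne. The fallback moves the aldol behind the coupling, setting out from 19 and 11. Propyne 19 is coupled with commercial 2-bromoprop-2-en-1-ol (PdCl2(PPh3)2, CuI, i-Pr2NH) to 2-methylidenepent-3-yn-1-ol F3. The same protoboration gives (3Z)-2-methylidene-4-(4,4,5,5-tetramethyl-1,3,2-dioxaborolan-2-yl)pent-3-en-1-ol F4, coupled in the same flask with 11 to the tetraenol 2-[(2E,4Z,6E)-8-(hydroxymethyl)-4,6-dimethylnona-2,4,6,8-tetraen-2-yl]-6-methoxy-3,5-dimethyl-4H-pyran-4-one F5. MnO2 gives the tetraenal (3E,5Z,7E)-8-(6-methoxy-3,5-dimethyl-4-oxo-4H-pyran-2-yl)-4,6-dimethyl-2-methylidenenona-3,5,7-trienal F6. Addition of F6 to enol borinate 16 under the conditions of step 8 passes through the diisopinocampheylboron aldolate F7 and returns to the route at 22.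

Step 11. Ring closure is not face-selective with respect to the side chain, so at best half of the material is 25. In addition, the phosphine collapse of 24 could give the regioisomeric epoxide, or the telescoped sequence may not be clean. The fallback sets out from 22: it is only heated, diene 23 is isolated, and the ring double bond next to the side-chain carbon is epoxidized directly with dimethyldioxirane (acetone, −20 °C). The reagent attacks the face opposite to pyranyl and side chain and is steered away from the other ring double bond by the quaternary-carbon methyl on that face. This returns to the route at 25 and makes no compound outside the list (F0).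

**Further compounds**
F1 | step 8 | (R)-4-benzyl-3-[(2R,3R)-4-bromo-3-hydroxy-2-methylpent-4-enoyl]-1,3-oxazolidin-2-one | C=C(Br)[C@H](O)[C@@H](C)C(=O)N1[C@H](Cc2ccccc2)COC1=O
F2 | step 8 | (2R,3R)-4-bromo-3-hydroxy-N-methoxy-N,2-dimethylpent-4-enamide | C=C(Br)[C@H](O)[C@@H](C)C(=O)N(C)OC
F3 | step 10 | 2-methylidenepent-3-yn-1-ol | CC#CC(=C)CO
F4 | step 10 | (3Z)-2-methylidene-4-(4,4,5,5-tetramethyl-1,3,2-dioxaborolan-2-yl)pent-3-en-1-ol | OCC(=C)/C=C(\C)B1OC(C)(C)C(C)(C)O1
F5 | step 10 | 2-[(2E,4Z,6E)-8-(hydroxymethyl)-4,6-dimethylnona-2,4,6,8-tetraen-2-yl]-6-methoxy-3,5-dimethyl-4H-pyran-4-one | COc1oc(/C(C)=C/C(C)=C\C(C)=C\C(=C)CO)c(C)c(=O)c1C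
F6 | step 10 | (3E,5Z,7E)-8-(6-methoxy-3,5-dimethyl-4-oxo-4H-pyran-2-yl)-4,6-dimethyl-2-methylidenenona-3,5,7-trienal | COc1oc(/C(C)=C/C(C)=C\C(C)=C\C(=C)C=O)c(C)c(=O)c1C
F7 | step 10 | diisopinocampheylboron aldolate of 22 | C=C([C@H](OB([C@H]1C[C@H]2C[C@H](C2(C)C)[C@@H]1C)[C@H]1C[C@H]2C[C@H](C2(C)C)[C@@H]1C)[C@@H](C)C(=O)CC)/C=C(C)/C=C(C)\C=C(/C)c1oc(OC)c(C)c(=O)c1C
F0 | step 11 | none | none
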